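## Retrosynthetic overview

1. Target 22 ⇐ diene diol 19 + angelic acid 20: a late, site-selective esterification of the secondary 6α-OH that leaves the tertiary 8α-OH free.
2. Diene side chain ⇐ C12 aldehyde 12 (fragment 1) + propanal as its N-tert-butylimine 14 (fragment 2): an intermolecular directed aldol condensation makes the C12–C13 bond and the 12E double bond, and a Wittig methylenation adds C15.
3. 6α,8α-Dioxygenation ⇐ 7-en-6-one 5 (α-face epoxidation, SmI2 opening, dissolving-metal reduction) ⇐ allylic oxidation of 7-ene 4.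
4. Alkene 4 ⇐ (+)-sclareolide 1 (lactone reduction, pivalate, dehydration).
5. Ring order: no carbocycle is built. The trans-decalin (rings A and B, with C5, C9, C10) comes intact from 1, whose lactone ring is opened in step 1.

Assumption: (+)-sclareolide, a bulk fragrance chemical, is taken as an allowed cheap starting material; names use labdane numbering (C17 on C8, C18/C19 on C4, C20 on C10; α = face opposite C20).

## Route

Step 1
Reactants: 1 (+)-sclareolide
Product: 2 13,14,15,16-tetranorlabdane-8α,12-diol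
Conditions: LiAlH4, THF, 0 °C to rt; H2O/NaOH work-up
Reagents that add atoms: none
Why: Hydride reduction of the γ-lactone (ester reduction) opens it to the 1,4-diol without touching C5, C8, C9 or C10, all of which come from 1.

Step 2
Reactants: 2 13,14,15,16-tetranorlabdane-8α,12-diol
Product: 3 8α-hydroxy-13,14,15,16-tetranorlabdan-12-yl pivalate
Conditions: PivCl, pyridine, DMAP (cat.), CH2Cl2, 0 °C
Reagents that add atoms: pivaloyl chloride CC(C)(C)C(Cl)=O
Why: Acylation (esterification) is selective for the primary over the hindered tertiary hydroxyl, and an ester is chosen over an ether because an ether oxygen would capture the C8 cation of the next step as a tetrahydrofuran.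

Step 3
Reactants: 3 8α-hydroxy-13,14,15,16-tetranorlabdan-12-yl pivalate
Product: 4 13,14,15,16-tetranorlabd-7-en-12-yl pivalate
Conditions: p-TsOH·H2O (10 mol%), toluene, 60 °C, stopped at full conversion; AgNO3–SiO2 chromatography
Reagents that add atoms: none
Why: E1 dehydration: the tertiary C8 cation loses the axial 7α-hydrogen faster than the hindered 9α-hydrogen, so the trisubstituted 7-ene is the main isomer (minor 8(17)- and 8-enes are removed on silver nitrate silica) and C9 stays as in 1.

Step 4
Reactants: 4 13,14,15,16-tetranorlabd-7-en-12-yl pivalate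
Product: 5 6-oxo-13,14,15,16-tetranorlabd-7-en-12-yl pivalate
Conditions: CrO3, 3,5-dimethylpyrazole, CH2Cl2, −20 °C
Reagents that add atoms: chromium trioxide O=[Cr](=O)=O
Why: Allylic oxidation by hexavalent chromium attacks the only allylic ring methylene (C6), the C9 methine and C17 methyl being far less reactive, and any C8 chromate ester transposes to the same conjugated 7-en-6-one.

Step 5
Reactants: 5 6-oxo-13,14,15,16-tetranorlabd-7-en-12-yl pivalate
Product: 6 7α,8α-epoxy-6-oxo-13,14,15,16-tetranorlabdan-12-yl pivalate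
Conditions: 30% H2O2, NaOH (0.5 equiv), MeOH, 0 °C to rt
Reagents that add atoms: hydrogen peroxide OO
Why: Weitz–Scheffer nucleophilic epoxidation: hydroperoxide adds to C8 from the α face because the β face of C8 is syn-axial to the C20 methyl, which sets C8 (oxygen α, methyl β) and C7.

Step 6
Reactants: 6 7α,8α-epoxy-6-oxo-13,14,15,16-tetranorlabdan-12-yl pivalate
Product: 7 8α-hydroxy-6-oxo-13,14,15,16-tetranorlabdan-12-yl pivalate
Conditions: SmI2 (2.5 equiv), THF/MeOH, −90 °C
Reagents that add atoms: none
Why: Reductive opening of an α,β-epoxy ketone by divalent samarium (ketyl, then enolate) cleaves only the C7–O bond, so the 8α oxygen stays and the β-hydroxy ketone is protonated by MeOH at low temperature before it can eliminate.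

Step 7
Reactants: 7 8α-hydroxy-6-oxo-13,14,15,16-tetranorlabdan-12-yl pivalate
Product: 9 13,14,15,16-tetranorlabdane-6α,8α,12-triol, via diol pivalate 8 (not isolated)
Conditions: Li (12 equiv), NH3(l)/THF/EtOH, −78 then −33 °C; NH4Cl
Reagents that add atoms: none
Why: Dissolving-metal (Bouveault–Blanc type) reduction gives the thermodynamically favoured equatorial 6α-alcohol, since an axial 6β-oxygen would be syn-axial to the C19 and C20 methyls, and the excess lithium then cleaves the pivalate.

Step 8
Reactants: 9 13,14,15,16-tetranorlabdane-6α,8α,12-triol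
Product: 10 6α,8α,12-tris(triethylsilyloxy)-13,14,15,16-tetranorlabdane
Conditions: Et3SiOTf (4.5 equiv), 2,6-lutidine, CH2Cl2, −78 to 0 °C
Reagents that add atoms: triethylsilyl trifluoromethanesulfonate CC[Si](CC)(CC)OS(=O)(=O)C(F)(F)F
Why: Silyl ether formation with the silyl triflate is forceful enough to cap the hindered tertiary 8α-hydroxyl, which must be masked so that it cannot add in oxa-Michael fashion to the enal made in step 12.

Step 9
Reactants: 10 6α,8α,12-tris(triethylsilyloxy)-13,14,15,16-tetranorlabdane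
Product: 11 6α,8α-bis(triethylsilyloxy)-13,14,15,16-tetranorlabdan-12-ol
Conditions: PPTS (0.2 equiv), MeOH/CH2Cl2, 0 °C
Reagents that add atoms: none
Why: Acid-catalysed methanolysis (selective desilylation) is orders of magnitude faster for the unhindered primary silyl ether than for the neopentyl-like secondary and the tertiary ones.

Step 10
Reactants: 11 6α,8α-bis(triethylsilyloxy)-13,14,15,16-tetranorlabdan-12-ol
Product: 12 6α,8α-bis(triethylsilyloxy)-13,14,15,16-tetranorlabdan-12-al
Conditions: (Pr4N)(RuO4) (5 mol%), NMO, 4 Å MS, CH2Cl2, rt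
Reagents that add atoms: none
Why: Ley–Griffith oxidation under neutral conditions stops cleanly at the aldehyde and leaves the silyl ethers and all stereocenters untouched.

Step 11
Reactants: 13 propanal
Product: 14 (E)-N-tert-butylpropan-1-imine
Conditions: t-BuNH2, neat, 0 °C; KOH pellets; distil
Reagents that add atoms: tert-butylamine CC(C)(C)N
Why: Imine condensation; the bulky N-tert-butyl group suppresses self-condensation and later directs metalation to the α-carbon.

Step 12
Reactants: 12 6α,8α-bis(triethylsilyloxy)-13,14,15,16-tetranorlabdan-12-al, 14 (E)-N-tert-butylpropan-1-imine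
Product: 17 (12E)-6α,8α-bis(triethylsilyloxy)-15-norlabd-12-en-14-al, via lithium aza-enolate 15 (not isolated), via lithium aldolate 16 (not isolated)
Conditions: 14, LiN(iPr)2, THF, −78 to 0 °C; 12, −78 °C; then aq. oxalic acid, THF, 0 °C to rt
Reagents that add atoms: none
Why: Directed intermolecular aldol condensation (Wittig directed aldol): the preformed aza-enolate of fragment 2 adds to the aldehyde of fragment 1 to make the C12–C13 bond without cross- or self-aldol scrambling, and acid hydrolysis with dehydration gives the conjugated enal as the thermodynamically favoured 12E isomer (C11 trans to CHO).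

Step 13
Reactants: 17 (12E)-6α,8α-bis(triethylsilyloxy)-15-norlabd-12-en-14-al
Product: 18 (12E)-6α,8α-bis(triethylsilyloxy)labda-12,14-diene
Conditions: Ph3PCH3Br, KOtBu, THF, 0 °C; then 17, 0 °C to rt
Reagents that add atoms: methyltriphenylphosphonium bromide C[P+](c1ccccc1)(c1ccccc1)c1ccccc1.[Br-]
Why: Wittig methylenation of the aldehyde adds C15 and completes the 12E,14-diene without touching the C12=C13 geometry.

Step 14
Reactants: 18 (12E)-6α,8α-bis(triethylsilyloxy)labda-12,14-diene
Product: 19 (12E)-labda-12,14-diene-6α,8α-diol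
Conditions: Bu4NF (4 equiv), THF, rt to 45 °C
Reagents that add atoms: none
Why: Fluoride-induced desilylation frees both hydroxyls under non-acidic conditions, which the acid-sensitive hydroxy diene requires.

Step 15
Reactants: 20 angelic acid
Product: 21 angelic 2,4,6-trichlorobenzoic anhydride
Conditions: 2,4,6-trichlorobenzoyl chloride, Et3N, toluene, rt; filter
Reagents that add atoms: 2,4,6-trichlorobenzoyl chloride O=C(Cl)c1c(Cl)cc(Cl)cc1Cl
Why: Yamaguchi mixed-anhydride formation activates angelic acid without a nucleophilic catalyst, so the Z double bond is not isomerised.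

Step 16
Reactants: 19 (12E)-labda-12,14-diene-6α,8α-diol, 21 angelic 2,4,6-trichlorobenzoic anhydride
Product: 22 (12E)-8α-hydroxylabda-12,14-dien-6α-yl angelate
Conditions: Et3N, toluene, 75 °C (no DMAP)
Reagents that add atoms: none
Why: Yamaguchi-type esterification: the secondary equatorial 6α-hydroxyl attacks the unhindered angeloyl carbonyl of the mixed anhydride while the tertiary 8α-hydroxyl is inert, and leaving out DMAP avoids addition–elimination isomerisation to the tiglate.

## Compound list

1 | (+)-sclareolide (8α,12-epoxy-13,14,15,16-tetranorlabdan-12-one) | O=C1C[C@@H]2[C@@]3(C)CCCC(C)(C)[C@@H]3CC[C@@]2(C)O1 | starting material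
2 | 13,14,15,16-tetranorlabdane-8α,12-diol | OCC[C@@H]1[C@@]2(C)CCCC(C)(C)[C@@H]2CC[C@@]1(C)O | intermediate
3 | 8α-hydroxy-13,14,15,16-tetranorlabdan-12-yl pivalate | CC(C)(C)C(=O)OCC[C@@H]1[C@@]2(C)CCCC(C)(C)[C@@H]2CC[C@@]1(C)O | intermediate
4 | 13,14,15,16-tetranorlabd-7-en-12-yl pivalate | CC(C)(C)C(=O)OCC[C@@H]1[C@@]2(C)CCCC(C)(C)[C@@H]2CC=C1C | intermediate
5 | 6-oxo-13,14,15,16-tetranorlabd-7-en-12-yl pivalate | CC(C)(C)C(=O)OCC[C@@H]1[C@@]2(C)CCCC(C)(C)[C@@H]2C(=O)C=C1C | intermediate
6 | 7α,8α-epoxy-6-oxo-13,14,15,16-tetranorlabdan-12-yl pivalate | CC(C)(C)C(=O)OCC[C@@H]1[C@@]2(C)CCCC(C)(C)[C@@H]2C(=O)[C@H]3O[C@@]13C | intermediate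
7 | 8α-hydroxy-6-oxo-13,14,15,16-tetranorlabdan-12-yl pivalate | CC(C)(C)C(=O)OCC[C@@H]1[C@@]2(C)CCCC(C)(C)[C@@H]2C(=O)C[C@@]1(C)O | intermediate
8 | 6α,8α-dihydroxy-13,14,15,16-tetranorlabdan-12-yl pivalate (diol pivalate) | CC(C)(C)C(=O)OCC[C@@H]1[C@@]2(C)CCCC(C)(C)[C@@H]2[C@@H](O)C[C@@]1(C)O | intermediate (not isolated)
9 | 13,14,15,16-tetranorlabdane-6α,8α,12-triol | OCC[C@@H]1[C@@]2(C)CCCC(C)(C)[C@@H]2[C@@H](O)C[C@@]1(C)O | intermediate
10 | 6α,8α,12-tris(triethylsilyloxy)-13,14,15,16-tetranorlabdane | CC[Si](CC)(CC)OCC[C@@H]1[C@@]2(C)CCCC(C)(C)[C@@H]2[C@@H](O[Si](CC)(CC)CC)C[C@@]1(C)O[Si](CC)(CC)CC | intermediate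
11 | 6α,8α-bis(triethylsilyloxy)-13,14,15,16-tetranorlabdan-12-ol | OCC[C@@H]1[C@@]2(C)CCCC(C)(C)[C@@H]2[C@@H](O[Si](CC)(CC)CC)C[C@@]1(C)O[Si](CC)(CC)CC | intermediate
12 | 6α,8α-bis(triethylsilyloxy)-13,14,15,16-tetranorlabdan-12-al | O=CC[C@@H]1[C@@]2(C)CCCC(C)(C)[C@@H]2[C@@H](O[Si](CC)(CC)CC)C[C@@]1(C)O[Si](CC)(CC)CC | intermediate
13 | propanal | CCC=O | starting material
14 | (E)-N-tert-butylpropan-1-imine | CC/C=N/C(C)(C)C | intermediate
15 | lithium aza-enolate of 14 (N-lithio-N-tert-butylprop-1-en-1-amine, C=C geometry not defined) | CC=CN([Li])C(C)(C)C | intermediate (not isolated)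
16 | lithium aldolate: lithium alkoxide of 12-hydroxy-6α,8α-bis(triethylsilyloxy)-15-norlabdan-14-al N-tert-butylimine (C12/C13 diastereomer mixture) | CC(/C=N/C(C)(C)C)C(O[Li])C[C@@H]1[C@@]2(C)CCCC(C)(C)[C@@H]2[C@@H](O[Si](CC)(CC)CC)C[C@@]1(C)O[Si](CC)(CC)CC | intermediate (not isolated)
17 | (12E)-6α,8α-bis(triethylsilyloxy)-15-norlabd-12-en-14-al | O=C/C(C)=C/C[C@@H]1[C@@]2(C)CCCC(C)(C)[C@@H]2[C@@H](O[Si](CC)(CC)CC)C[C@@]1(C)O[Si](CC)(CC)CC | intermediate
18 | (12E)-6α,8α-bis(triethylsilyloxy)labda-12,14-diene | C=C/C(C)=C/C[C@@H]1[C@@]2(C)CCCC(C)(C)[C@@H]2[C@@H](O[Si](CC)(CC)CC)C[C@@]1(C)O[Si](CC)(CC)CC | intermediate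
19 | (12E)-labda-12,14-diene-6α,8α-diol | C=C/C(C)=C/C[C@@H]1[C@@]2(C)CCCC(C)(C)[C@@H]2[C@@H](O)C[C@@]1(C)O | intermediate
20 | angelic acid, (Z)-2-methylbut-2-enoic acid | C/C=C(/C)C(=O)O | starting material
21 | angelic 2,4,6-trichlorobenzoic anhydride | C/C=C(/C)C(=O)OC(=O)c1c(Cl)cc(Cl)cc1Cl | intermediate
22 | (12E)-8α-hydroxylabda-12,14-dien-6α-yl angelate (CNP0582767.1) | C=C/C(C)=C/C[C@@H]1[C@@]2(C)CCCC(C)(C)[C@@H]2[C@@H](OC(=O)/C(C)=C\C)C[C@@]1(C)O | target

## Step count and risks

Total step count: 16. Longest linear sequence: 14 steps (1 to 10, 12, 13, 14, 16); steps 11 and 15 are one-step side branches.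

Stereocenters: C5, C9 and C10 come from 1 and are never broken. C8 is erased in step 3 and reset in step 5. C6 is set in step 7. The 12E alkene is set in step 12, and the angelate Z alkene comes from 20.

Three steps most likely to fail:

Step 3 (regiochemistry of the dehydration). Prolonged acid drifts the 7-ene towards the tetrasubstituted 8-ene, and the isomers are hard to separate. Fallback: set out from 3. SOCl2 and pyridine in CH2Cl2 at −78 °C eliminate the chlorosulfite kinetically across the methyl group and give mainly the exocyclic alkene 13,14,15,16-tetranorlabd-8(17)-en-12-yl pivalate F1. RhCl3·3H2O (5 mol%) in EtOH at 75 °C then moves the double bond into the ring through an allyl rhodium hydride, which forms at the accessible C7 methylene and not at the hindered C9 methine. The route is rejoined at 4.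

Step 5 (epoxidation of a hindered β,β-disubstituted enone). Hydroperoxide addition at C8 may be slow, and base may enolise the ketone instead. Fallback: set out from 5. Conjugate borylation with B2pin2 and MeOH in THF, catalysed by CuCl, NaOtBu and Xantphos (4,5-bis(diphenylphosphino)-9,9-dimethylxanthene), delivers boron to the α face of C8 and gives the β-boryl ketone 6-oxo-8α-(4,4,5,5-tetramethyl-1,3,2-dioxaborolan-2-yl)-13,14,15,16-tetranorlabdan-12-yl pivalate F2. NaBO3·4H2O in THF/H2O oxidises the C–B bond with retention. This replaces steps 5 and 6 and comes back at 7.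

Step 16 (angeloylation of the hindered 6α-hydroxyl). The acylation may be sluggish, and forcing it risks Z-to-E isomerisation to the tiglate. Fallback: set out from 19. EDC·HCl and DMAP in CH2Cl2 esterify the 6α-hydroxyl with 2-[bis(2,2,2-trifluoroethoxy)phosphoryl]propanoic acid, giving (12E)-8α-hydroxylabda-12,14-dien-6α-yl 2-[bis(2,2,2-trifluoroethoxy)phosphoryl]propanoate F3. A Still–Gennari olefination with acetaldehyde (KN(SiMe3)2, 18-crown-6, THF, −78 °C) then builds the Z-configured 2-methylbut-2-enoate directly on the ester and arrives at 22.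

## Further compounds

F1 | step 3 | 13,14,15,16-tetranorlabd-8(17)-en-12-yl pivalate | CC(C)(C)C(=O)OCC[C@@H]1[C@@]2(C)CCCC(C)(C)[C@@H]2CCC1=C
F2 | step 5 | 6-oxo-8α-(4,4,5,5-tetramethyl-1,3,2-dioxaborolan-2-yl)-13,14,15,16-tetranorlabdan-12-yl pivalate | CC(C)(C)C(=O)OCC[C@@H]1[C@@]2(C)CCCC(C)(C)[C@@H]2C(=O)C[C@@]1(C)B1OC(C)(C)C(C)(C)O1
F3 | step 16 | (12E)-8α-hydroxylabda-12,14-dien-6α-yl 2-[bis(2,2,2-trifluoroethoxy)phosphoryl]propanoate (mixture at the phosphonate α-carbon) | C=C/C(C)=C/C[C@@H]1[C@@]2(C)CCCC(C)(C)[C@@H]2[C@@H](OC(=O)C(C)P(=O)(OCC(F)(F)F)OCC(F)(F)F)C[C@@]1(C)O
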